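Late in a closed flask the first question is where Sub stops, and for the ochre flask, charged like teal, a subtraction answers it. Sub and Rgt are used one for one, so [Sub] minus [Rgt] stays at 20.0 mM in the teal flask. This is the excess, the charge of Sub minus the charge of Rgt, with what complexes hold counted. Rgt is the limiting reagent, its charge being smaller than that of Sub, so the ochre flask has a floor of 20.0% of its Sub.

| flask | Sub | Rgt | Cat | Prd | time |
|---|---|---|---|---|---|
| teal | 100 mM | 80.0 mM | 10.0 mM |  |  |
| violet | 40.0 mM | 20.0 mM | 10.0 mM |  |  |
| blue | 100 mM | 80.0 mM | 20.0 mM |  |  |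
| green | 100 mM | 80.0 mM | 10.0 mM | 30.0 mM |  |
| ochre | 100 mM | 80.0 mM | 10.0 mM |  | 900 min |

| teal run: time / min | teal run: [Sub] / mM | violet run: time / min | violet run: [Sub] / mM | blue run: time / min | blue run: [Sub] / mM | green run: time / min | green run: [Sub] / mM |
|---|---|---|---|---|---|---|---|
| 25 | 87.0 | 25 | 36.8 | 25 | 75.8 | 25 | 86.5 |
| 50 | 73.3 | 50 | 33.0 | 50 | 53.1 | 50 | 75.4 |
| 75 | 64.6 | 75 | 27.6 | 75 | 38.6 | 75 | 63.3 |
| 100 | 58.0 | 100 | 24.9 | 100 | 28.4 | 100 | 57.0 |
| 120 | 52.7 | 120 | 23.1 | 120 | 24.2 | 120 | 54.1 |
| 150 | 47.4 | 150 | 21.1 | 150 | 21.3 | 150 | 47.2 |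

(readings scatter by 0.5 mM)

- Overall: Sub + Rgt -> Prd, with Cat as catalyst.
- Constant volume, constant temperature.
- What is held in complexes is read along with the free species.
- "The second partner" is Rgt.
- An order is taken over about fifteen percent of the charge, up and down.

- apparent order in [Cat] of the starting rate, round the charge of the teal run (the rate where two percent of its Sub have turned into Prd)
- the violet run starts with 60.0 mM less of Sub and of Rgt than the teal run, and with no Prd. Compared where both hold the same amount of Sub, once fifteen percent of what the violet run was charged with has turned into Prd, is the violet run faster, slower or alike (within a tenth)?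
- Sub in the ochre run at 900 min, as a share of the Sub charged

The readings hold an apparent contradiction. Between 120 min and 150 min the teal flask loses Sub at 0.177 mM min⁻¹, with [Sub] near 50.0 mM and [Rgt] near 30.0 mM. Between 25 min and 75 min the violet flask, with [Sub] near 32.2 mM and [Rgt] near 12.2 mM, reads 0.184 mM min⁻¹, about the same, on much less of both partners.

The excess clears this up. Violet has 20.0 mM too, so once teal has used 60.0 mM it holds violet's charge, 40.0 mM of Sub and 20.0 mM of Rgt. The two flasks lie on one line, and teal differs there by the Prd it has made and the age of its catalyst. Prd looks harmless, since the green flask, with 30.0 mM added, reads 47.2 mM at 150 min against 47.4 mM for teal. We therefore suspect that the catalyst ages.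

If teal's rate merely followed its Rgt, it would be 0.0717 mM min⁻¹ at violet's point, so we expect violet to be faster, by about 2.57. For ochre, teal's late rate over its Rgt gives 0.00588 min⁻¹. Taking half of that as a guess for ageing, from teal's last reading on, we estimate about 23.0% of the Sub in the ochre flask at 900 min; this is a point estimate, not a ceiling, and the firm bound is the floor below it.

The forecast gives 0.9 (0.75 to 1.05) for the order in [Cat], faster for violet and 23% (20% to 32%) for ochre, reasoning that “Rgt limits the run, so the floor is 20%”. The flask gives an order of 0.61, violet faster, and 21.3% for ochre.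

    L + Sub → Cat.Sub (5.604 L mol⁻¹ min⁻¹)
    Cat.Sub + Rgt → X (6.240 L mol⁻¹ min⁻¹)
    X → Prd + L (0.1440 min⁻¹)
    L + Rgt → E + Rgt (1.050 L mol⁻¹ min⁻¹)
    Cat + Rgt → L + Rgt (1.068 L mol⁻¹ min⁻¹)

By the excess, ochre's 21.3% leaves 1.29 mM of Rgt at 900 min, bound forms counted. The last blue reading, with twice the Cat, leaves 1.30 mM by the same subtraction at 150 min. Teal lags behind fresh violet on their common line due to the passing of L + Rgt into E + Rgt: the rate of violet over teal at equal Sub is 3.3, and in the simulated run without that step it is 0.56.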